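Start from the leftover: at any stop, the flask still owes the distance between the target it holds and its ceiling, and the earlier runs show how fast that distance shrinks.

| flask | starting material | other conformer | remark | time |
|---|---|---|---|---|
| eta | 20 mM | 2.5 mM | run made earlier |  |
| zeta | 20 mM | 10 mM | run made earlier |  |
| delta | 10 mM | 5 mM | run made earlier |  |
| Tuesday's | 20 mM | 5.00 mM |  | 1.5 h |
| Sunday's | 20 mM | 5.00 mM |  | 6.0 h |

- eta (time / h: target / %): 0.500: 9; 1.00: 19; 2.00: 34; 4.00: 46; 8.00: 64
- zeta (time / h: target / %): 0.500: 2; 1.00: 16; 2.00: 25; 4.00: 38; 8.00: 47
- delta (time / h: target / %): 0.500: 6; 1.00: 15; 2.00: 23; 4.00: 35; 8.00: 49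

(scatter of a reading: 2 percentage points)

- the earlier runs were read with a standard deviation of 2 percentage points
- in a conversion other conformer counts as not yet reacted; third conformer counts as reacted

- the flask that ends with the higher amount of target, in percent of the starting material and other conformer together charged, or "neither" when 2 percentage points or less lies between them (Tuesday's / Sunday's / neither)
- final target, as a percentage of the starting material and other conformer together charged, in Tuesday's
- final target, as a percentage of the starting material and other conformer together charged, in Sunday's

Divide each target reading by the fraction of the charge that was starting material. At 8.00 h the eta, zeta and delta runs then read 0.720, 0.705 and 0.735, although other conformer went from 2.5 mM in eta to 10 mM in zeta. Call this the yield on starting material. Averaged over the runs, it reads 0.537 at 4.00 h and 0.720 at 8.00 h.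

Now solve both ends and join them. If the leftover shrinks by one factor in each equal stretch of time, the second stretch gains 0.340 of what the first gained. That reads the ceiling at 0.814, with the scatter of the readings in it. The half-time, the time in which the leftover halves (an apparent first-order half-life), reads 2.57 h.

That gives the ladder. Tuesday's stops first, at 1.5 h, after 0.584 half-times, with 0.667 of the leftover still open. Sunday's stops at 6.0 h, after 2.33 half-times, with 0.198 open. Starting material is 0.800 of each charge, so my reckoning gives 21.7 % for Tuesday's and 52.2 % for Sunday's.

The forecast names Sunday's, with 24 % (21 % to 27 %) for Tuesday's and 52 % (47 % to 57 %) for Sunday's, holding that “the other conformer looks like a spectator”. Its Tuesday's figure stands above mine.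

The flasks give 21.5 % in Tuesday's and 51.9 % in Sunday's, so Sunday's ends higher.

    starting material ⇌ other conformer (K = 0.780, k = 9.90 × 10⁻⁴ /min)
    starting material → target (k = 0.00360 /min)
    other conformer → isomer of the product (k = 0.0160 /min)
    other conformer ⇌ third conformer (K = 35.0, k = 9.90 × 10⁻⁴ /min)
    third conformer → third product (k = 0.0150 /min)
    2 other conformer → homo dimer (k = 0.0630 /M/min)

Sunday's has not come to rest at 6.00 h: 16.1 % of the charge still stands as starting material, and the target lacks 0.199 of its value at 60.0 h, against the 0.198 that the half-time gave. A neighbour of Sunday's, the same flask with 8.5 mM of other conformer, has a starting-material share of 0.702, so the same half-time gives 45.8 % at 6.00 h, and that neighbour holds 46.0 %. Ten times the time adds 13 percentage points of target to Sunday's, and isomer of the product goes from 28.6 % to 32.7 %, while at 60.0 h starting material stands at 0 % and target at 64.8 %.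

(All runs are simulated from invented constants, noise included.)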